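## The problem

Compound 31 is a 1-aryl-2,3-diaroyl-1,2-dihydronaphthalene. Benzene ring A (C4a, C5, C6, C7, C8, C8a) carries H at C5, hydroxyls at C6 and C7 and a methoxy group at C8. It is fused to the half-saturated ring B (C1 to C4), whose C3=C4 bond is conjugated with ring A and with the aroyl group on C3. Two neighbouring stereocentres are needed: C1 (R) carries the 3,4-dihydroxy-2-methoxyphenyl group, C2 (R) carries the second 4-hydroxybenzoyl group, and the two substituents are cis on ring B. C1 is doubly benzylic but not acidic, so it can be set early and then used to direct C2. The reverse is not possible: the C2 hydrogen lies alpha to a ketone and next to the C3=C4 bond and is lost to mild base or acid. The cis arrangement is expected to be the less stable one, because it pushes one large group out of the pseudo-axial position favoured by the C8 methoxy and the C3 aroyl group. It must therefore come from a kinetic event, after which only neutral or cold conditions are allowed. Six phenols, four of them in two catechol units, rule out strong base and oxidants at the end; the C3=C4 bond can migrate to C2=C3, and the dihydronaphthalene can aromatise. The key step rests on one feature: the six ring A carbons fall into three two-carbon pieces, C4a/C5, C6/C7 and C8/C8a, and C4a and C8a are already linked through C4=C3–C2–C1. A terminal alkyne (C4a≡C5) and a methoxyalkyne (C8a≡C8) on one chain, plus one symmetric alkyne for C6/C7, therefore hold every atom of rings A and B.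

## Retrosynthesis

**Phenol unmasking, 31 from 30 from 28.** The last operations change functional groups only. The four phenols that run through the whole route are carried as benzyl ethers, so 31 goes back to 30. Benzyl is preferred to acetal or silyl ethers because it survives the silyl triflate, bromine, amide bases and fluoride used earlier, and because the benzyl-protected ketones 6 and 16 can be bought. The C6 and C7 hydroxyls of 30 go back to the two carbon–boron bonds of 28, so these oxygens enter as substituents of a stable symmetric alkyne. The forward steps must use no base, no protic acid and no oxidant that attacks a catechol or the enone.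

**Key cut, 28 from 26 and 27.** The bonds C5–C6, C7–C8 and C4a–C8a are cut together. This removes ring A and ring B at once and gives the open-chain enediyne 26 and the diboryl alkyne 27. Cutting a single ring B bond instead would need a pentasubstituted ring A made beforehand and an acid- or base-mediated closure next to C2. The threefold cut places OMe, two boron atoms and H on ring A by construction. Compound 26 has no ring besides its aryl groups. It must hold C1 and C2, the (E)-C3=C4 bond (ethynyl group and C2 on the same side), the terminal alkyne and the methoxyalkyne. The forward reaction is a metal-mediated [2+2+2] cycloaddition under neutral conditions, and it must favour the crossed product over oligomers of 26.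

**C2–H bond, 26 from 24.** The C2 configuration is assigned to the last operation before the cycloaddition: deprotonation of the epimer mixture 24 to the dienolate 25 and kinetic protonation. This makes every earlier basic step harmless for C2 and needs only C1 as the controlling element. Compound 24 comes from the silylalkyne 23 by removal of silicon.

**C3=C4 and C2–C3, 23 from 18 and 19, 18 from 15 and 16.** The double bond is cut by a retro-aldol condensation into the 1,4-diketone 18 and the ynal 19. The C2–C3 bond is then cut into the ketone 15 and the bromoketone 16. Attaching the whole enynone unit to C2 in one step would need alpha-alkenylation of a ketone with a halide that is itself a conjugate acceptor, which has no sound precedent. Two ordinary enolate reactions are preferred. Compound 15 has one stereocentre and one ketone.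

**C8a≡C8 triple bond, 15 from 13 from 11 from 8.** The methoxyalkyne is traced to a CH2–CHO group through the enol ether 11 and the bromo enol ether 13. Bringing in the whole C8a≡C8–OMe unit as a nucleophile would need substitution at the secondary benzylic carbon C1 or a conjugate addition, and neither is established for this kind of nucleophile. Elimination on a chain already bonded to C1 uses only known reactions. The eliminating base must not remove the C1 hydrogen.

**C1–C2 bond, 8 from 5 and 7.** The keto aldehyde 8 is cut between C1 and C2 into the enal 5 and the silyl enol ether 7. An amine-catalysed conjugate addition sets C1. It delivers the aldehyde oxidation level at C8 and the ketone on C2 directly, with no later redox or decarboxylation step.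

**Building blocks.** Enal 5 comes from aldehyde 3 and the two-carbon ylide 4 (C8a and C8). Aldehyde 3 comes from 1 through 2 by selective etherification. Compound 7 comes from 6.

## Roads not taken

Alternative 1: The C4–C4a bond is cut while the two ketones are hidden as a 2,5-diarylfuran. The forward key step treats the furan aldehyde A2, whose C1 carries two identical aryl rings, with a chiral BINOL-derived N-triflylphosphoramide. One of the two enantiotopic rings attacks the formyl carbon (Friedel–Crafts hydroxyalkylation), which closes ring B and fixes C1 in A1. The merits are real. Ring A and the pendant ring come from one building block, all oxygen atoms are present from the start, and C2 cannot epimerise while the ketones are masked. The road is also shorter on paper than the chosen one and needs neither an ynol ether nor a late C–B oxidation. The weak points lie after the key step. The carbinol in A1 is benzylic and furfurylic and ionises under the same acid. Opening the furan to the two ketone groups with C2 saturated is uphill and needs strong acid, and C2 would then settle under equilibrium, which favours trans. The C1 hydrogen, flanked by three arenes, is also open to oxidation. Against its brevity the chosen plan sets a neutral ring closure and a C2 centre that is never equilibrated.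

Alternative 2: The C3=C4 bond is cut by alkyne–carbonyl metathesis. The benzaldehyde A4 carries C1, C2 and an arylethynyl group on C2; with FeCl3 or In(OTf)3 it should give A3, the alkyne carbon C3 attacking the formyl carbon C4 and the distal alkyne carbon becoming the C3 aroyl ketone. This closure is documented for the 3-acyl-1,2-dihydronaphthalene ring type, is atom-economic and makes the enone and ring B together. In precedent for ring B and probably in step count this road is better than the chosen one. Its cost is threefold. Ring A of A4 must be assembled as a pentasubstituted benzaldehyde by classical arene chemistry. The formyl group is deactivated by three donor oxygens. And a Lewis acid meets a C2 hydrogen alpha to a ketone both before and after closure, so the cis arrangement is at risk, as are the aryl silyl ethers. The chosen plan answers with a regiospecific construction of ring A and a closure with no acid present.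

Alternative 3: The C1–C2 bond is cut. The diaryl carbinol A6 is dehydrated by a chiral phosphoric acid to a para-quinone methide on the pendant ring, and the enol of the C2 ketone adds to C1 to give A5. Both stereocentres arise in one catalytic step and late, the free para-hydroxyl of the target does the activation, and A6 is convergent. In stereocentres made per step this road is better. Its doubts concern control. The carbinol lies between two electron-rich rings and can ionise without the catalyst. The acid that closes the ring also equilibrates C2 toward trans. The free catechol needs protection different from the other phenols and is sensitive to air. The chosen plan sets C1 and C2 in two separately controlled steps and closes the ring under neutral conditions.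

Key step: step 13

Remark: atom labels C1 to C8a are those of the core of 31 and are used for the same carbons in all intermediates; 4, 6, 16, 19 and 27 are taken as purchasable; all compounds containing the methoxyalkyne are purified on base-washed silica and kept away from carboxylic acids.

## Route

Step 1
Reactants: 1 2,3,4-trihydroxybenzaldehyde
Product: 2 3,4-bis(benzyloxy)-2-hydroxybenzaldehyde
Conditions: BnBr (2.05 equiv), K2CO3 (2.1 equiv), DMF, 0 °C to rt
Reagents that add atoms: benzyl bromide, BrCc1ccccc1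
Why: Williamson ether synthesis; the C2 hydroxyl is hydrogen-bonded to the formyl oxygen and is the least acidic and least nucleophilic, so two equivalents of benzyl bromide should take the C4 and C3 hydroxyls and leave it free.

Step 2
Reactants: 2 3,4-bis(benzyloxy)-2-hydroxybenzaldehyde
Product: 3 3,4-bis(benzyloxy)-2-methoxybenzaldehyde
Conditions: MeI (3 equiv), K2CO3, DMF, 40 °C
Reagents that add atoms: iodomethane, CI
Why: Williamson O-methylation of the remaining chelated phenol; excess iodomethane and gentle warming overcome the hydrogen bond and install the methoxy group of the pendant ring.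

Step 3
Reactants: 3 3,4-bis(benzyloxy)-2-methoxybenzaldehyde; 4 (triphenylphosphoranylidene)acetaldehyde
Product: 5 (2E)-3-[3,4-bis(benzyloxy)-2-methoxyphenyl]prop-2-enal
Conditions: toluene, 90 °C
Reagents that add atoms: none
Why: Wittig olefination with a stabilised ylide gives the (E)-enal; the two carbons brought in become C8a and C8.

Step 4
Reactants: 6 1-[4-(benzyloxy)phenyl]ethanone
Product: 7 {1-[4-(benzyloxy)phenyl]ethenyl}oxy(trimethyl)silane
Conditions: Me3SiOTf (1.2 equiv), Et3N (1.5 equiv), CH2Cl2, 0 °C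
Reagents that add atoms: trimethylsilyl trifluoromethanesulfonate, C[Si](C)(C)OS(=O)(=O)C(F)(F)F
Why: Silyl enol ether formation by soft enolisation; the ketone has only one enolisable position.

Step 5
Reactants: 5 (2E)-3-[3,4-bis(benzyloxy)-2-methoxyphenyl]prop-2-enal; 7 {1-[4-(benzyloxy)phenyl]ethenyl}oxy(trimethyl)silane
Product: 8 (3R)-3-[3,4-bis(benzyloxy)-2-methoxyphenyl]-5-[4-(benzyloxy)phenyl]-5-oxopentanal
Conditions: (2S,5S)-5-benzyl-2-tert-butyl-3-methylimidazolidin-4-one (20 mol%), 2,4-dinitrobenzoic acid (20 mol%), 7 (1.5 equiv), CH2Cl2, H2O (3 equiv), −40 °C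
Reagents that add atoms: water, O
Why: Iminium-catalysed Mukaiyama–Michael addition, known for acetophenone silyl enol ethers and cinnamaldehydes: the amine salt turns 5 into an (E)-iminium ion whose benzyl group covers one face, 7 adds to the open Si face of C1 and forms C1–C2, and hydrolysis releases the aldehyde. The catalyst alone sets C1, expected as (3R)-8; the mirror-image catalyst is available should the sense prove opposite.

Step 6
Reactants: 8 (3R)-3-[3,4-bis(benzyloxy)-2-methoxyphenyl]-5-[4-(benzyloxy)phenyl]-5-oxopentanal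
Product: 11 (3S)-3-[3,4-bis(benzyloxy)-2-methoxyphenyl]-1-[4-(benzyloxy)phenyl]-5-methoxypent-4-en-1-one (E/Z mixture), via dimethyl acetal 9 (not isolated), via silyl dienyl ether 10 (not isolated)
Conditions: HC(OMe)3, MeOH, pyridinium p-toluenesulfonate (5 mol%), rt; evaporation; then Me3SiOTf (2.5 equiv), i-Pr2NEt (3.5 equiv), CH2Cl2, −20 °C to rt; then K2CO3 (cat.), MeOH, 0 °C
Reagents that add atoms: methanol, CO; trimethyl orthoformate, COC(OC)OC
Why: Acetalisation of the aldehyde only (the aryl ketone is far less reactive), then silyl-triflate-induced ionisation of the acetal and loss of a proton from C8a to the hindered amine give the methyl enol ether; the ketone is silylated on the way and freed again by methanolysis. C1 is not touched and the E/Z ratio has no consequence.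

Step 7
Reactants: 11 (3S)-3-[3,4-bis(benzyloxy)-2-methoxyphenyl]-1-[4-(benzyloxy)phenyl]-5-methoxypent-4-en-1-one
Product: 13 (3R)-3-[3,4-bis(benzyloxy)-2-methoxyphenyl]-1-[4-(benzyloxy)phenyl]-4-bromo-5-methoxypent-4-en-1-one (E/Z mixture), via dibromide 12 (not isolated)
Conditions: Br2 (1.0 equiv), CH2Cl2, −78 °C; then DBU (2.2 equiv), −78 to 0 °C
Reagents that add atoms: bromine, BrBr
Why: Electrophilic bromination of an enol ether followed by dehydrobromination, the classical entry to 2-bromovinyl ethers: the enol ether is by far the most nucleophilic π-bond, and the amidine removes HBr across C8a–C8 with loss of the labile bromide next to oxygen. One equivalent of bromine at −78 °C should spare the alkoxyarenes and the ketone.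

Step 8
Reactants: 13 (3R)-3-[3,4-bis(benzyloxy)-2-methoxyphenyl]-1-[4-(benzyloxy)phenyl]-4-bromo-5-methoxypent-4-en-1-one
Product: 15 (3S)-3-[3,4-bis(benzyloxy)-2-methoxyphenyl]-1-[4-(benzyloxy)phenyl]-5-methoxypent-4-yn-1-one, via lithium enolate 14 (not isolated)
Conditions: LiN(i-Pr)2 (2.5 equiv), THF, −78 to −30 °C; aqueous NH4Cl
Reagents that add atoms: none
Why: Base-induced dehydrobromination of a 2-bromovinyl ether to a 1-alkoxyalkyne: the amide removes the vinylic hydrogen next to oxygen and bromide leaves from C8a. One equivalent of base stores the ketone as its enolate, whose charge next to C1 also keeps the C1 hydrogen from being removed, so C1 should keep its configuration.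

Step 9
Reactants: 15 (3S)-3-[3,4-bis(benzyloxy)-2-methoxyphenyl]-1-[4-(benzyloxy)phenyl]-5-methoxypent-4-yn-1-one; 16 1-[4-(benzyloxy)phenyl]-2-bromoethanone
Product: 18 2-{(1S)-1-[3,4-bis(benzyloxy)-2-methoxyphenyl]-3-methoxyprop-2-yn-1-yl}-1,4-bis[4-(benzyloxy)phenyl]butane-1,4-dione (both C2 epimers), via sodium enolate 17 (not isolated)
Conditions: NaN(SiMe3)2 (1.05 equiv), THF, −78 °C; then 16, −78 to −40 °C
Reagents that add atoms: none
Why: Enolate alkylation with an α-bromo ketone (SN2) forms C2–C3 and the 1,4-diketone; the isolated ketone 15 is deprotonated with the sodium amide because the sodium enolate is more nucleophilic than a lithium enolate and needs no polar additive, and α-halo ketones are among the fastest SN2 electrophiles, which should let C-alkylation outrun proton transfer at low temperature. Both C2 epimers are acceptable because C2 is set anew in step 12; the methoxyalkyne is inert to base.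

Step 10
Reactants: 18 2-{(1S)-1-[3,4-bis(benzyloxy)-2-methoxyphenyl]-3-methoxyprop-2-yn-1-yl}-1,4-bis[4-(benzyloxy)phenyl]butane-1,4-dione; 19 3-(trimethylsilyl)prop-2-ynal
Product: 23 (2E)-3-{(1S)-1-[3,4-bis(benzyloxy)-2-methoxyphenyl]-3-methoxyprop-2-yn-1-yl}-1,4-bis[4-(benzyloxy)phenyl]-2-[3-(trimethylsilyl)prop-2-yn-1-ylidene]butane-1,4-dione (both C2 epimers), via lithium enolate 20 (not isolated), via lithium aldolate 21 (not isolated), via acetate 22 (not isolated)
Conditions: LiN(i-Pr)2 (1.05 equiv), THF, −78 °C; then 19; then Ac2O, −78 to 0 °C; then DBU (2 equiv), 0 °C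
Reagents that add atoms: none
Why: Directed aldol condensation: kinetic deprotonation takes the unhindered C3 methylene over the C2 methine, the enolate adds 1,2 to the ynal, and the acetylated aldol loses acetate by E1cB elimination. The (E)-alkene, with the alkynyl group cis to C2 and away from the C3 aroyl group, is expected as the main isomer; acetic anhydride replaces a sulfonyl chloride to keep strong electrophiles and free acid away from the methoxyalkyne.

Step 11
Reactants: 23 (2E)-3-{(1S)-1-[3,4-bis(benzyloxy)-2-methoxyphenyl]-3-methoxyprop-2-yn-1-yl}-1,4-bis[4-(benzyloxy)phenyl]-2-[3-(trimethylsilyl)prop-2-yn-1-ylidene]butane-1,4-dione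
Product: 24 (2E)-3-{(1S)-1-[3,4-bis(benzyloxy)-2-methoxyphenyl]-3-methoxyprop-2-yn-1-yl}-1,4-bis[4-(benzyloxy)phenyl]-2-(prop-2-yn-1-ylidene)butane-1,4-dione (both C2 epimers)
Conditions: Bu4NF (1.05 equiv), THF–H2O (20:1), −40 °C
Reagents that add atoms: none
Why: Fluoride-induced protodesilylation of an alkynylsilane, fast for an alkyne conjugated to an enone; low temperature and water as proton source limit conjugate additions, and epimerisation at C2 is irrelevant at this stage.

Step 12
Reactants: 24 (2E)-3-{(1S)-1-[3,4-bis(benzyloxy)-2-methoxyphenyl]-3-methoxyprop-2-yn-1-yl}-1,4-bis[4-(benzyloxy)phenyl]-2-(prop-2-yn-1-ylidene)butane-1,4-dione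
Product: 26 (2E,3R)-3-{(1S)-1-[3,4-bis(benzyloxy)-2-methoxyphenyl]-3-methoxyprop-2-yn-1-yl}-1,4-bis[4-(benzyloxy)phenyl]-2-(prop-2-yn-1-ylidene)butane-1,4-dione, via lithium dienolate 25 (not isolated)
Conditions: LiN(SiMe3)2 (1.05 equiv), THF, −78 °C; then saturated aqueous NH4Cl in one portion, −78 °C
Reagents that add atoms: none
Why: Enolate formation and diastereoselective kinetic protonation: the C2 hydrogen is the most acidic in 24, both epimers give the same dienolate, and a dienolate is protonated fastest at its α-carbon, here C2. Allylic 1,3-strain holds the C1 hydrogen in the enolate plane, the proton arrives on the face away from the C1 aryl group, and C2 becomes (R) next to (S)-C1, the relationship that is cis in ring B.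

Step 13
Reactants: 26 (2E,3R)-3-{(1S)-1-[3,4-bis(benzyloxy)-2-methoxyphenyl]-3-methoxyprop-2-yn-1-yl}-1,4-bis[4-(benzyloxy)phenyl]-2-(prop-2-yn-1-ylidene)butane-1,4-dione; 27 2,2'-(ethyne-1,2-diyl)bis(4,4,5,5-tetramethyl-1,3,2-dioxaborolane)
Product: 28 {(1R,2R)-1-[3,4-bis(benzyloxy)-2-methoxyphenyl]-8-methoxy-6,7-bis(4,4,5,5-tetramethyl-1,3,2-dioxaborolan-2-yl)-1,2-dihydronaphthalene-2,3-diyl}bis{[4-(benzyloxy)phenyl]methanone}
Conditions: CpCo(CO)2 (30 mol%), 27 (3 equiv), degassed toluene, hν (visible lamp), 110 °C, 26 added over 6 h by syringe pump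
Reagents that add atoms: none
Why: Loss of CO from CpCo(CO)2 gives a CpCo fragment that binds the two alkynes of 26 and couples them oxidatively to a cobaltacyclopentadiene; because C4a and C8a are tied by the chain C4=C3–C2–C1, this coupling forms C4a–C8a and closes ring B as a six-membered ring fused to the metallacycle. Alkyne 27 then coordinates and inserts, and reductive elimination forms C5–C6 and C7–C8, which closes ring A as the arene and frees the cobalt fragment. The closest known reaction type is the cobalt-mediated [2+2+2] cocyclisation of α,ω-diynes with alkynylboronates or with bis(trimethylsilyl)ethyne, which tolerates 1-alkoxyalkynes, ketones and ethers. No stereocentre is formed, and C1 and C2 are spectators in a neutral, aprotic medium. The selectivity needed is crossed over homo-cyclotrimerisation: the (E)-alkene holds C4a on the side of C2 so that the two chain alkynes pair within one molecule, 26 is kept dilute by slow addition, and the hindered 27, used in excess, does not trimerise with itself. Regiochemistry is fixed by the tether for C4a and C8a and is void for the symmetric 27, so OMe ends at C8, H at C5 and boron at C6 and C7. If heat endangers C2, CpCo(C2H4)2 should effect the same cocyclisation at or below room temperature.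

Step 14
Reactants: 28 {(1R,2R)-1-[3,4-bis(benzyloxy)-2-methoxyphenyl]-8-methoxy-6,7-bis(4,4,5,5-tetramethyl-1,3,2-dioxaborolan-2-yl)-1,2-dihydronaphthalene-2,3-diyl}bis{[4-(benzyloxy)phenyl]methanone}
Product: 30 {(1R,2R)-1-[3,4-bis(benzyloxy)-2-methoxyphenyl]-6,7-dihydroxy-8-methoxy-1,2-dihydronaphthalene-2,3-diyl}bis{[4-(benzyloxy)phenyl]methanone}, via bis(borate) 29 (not isolated)
Conditions: Me3NO (anhydrous, 4 equiv), CH2Cl2, rt; then pH 7 phosphate buffer
Reagents that add atoms: trimethylamine N-oxide, C[N+](C)(C)[O-]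
Why: Oxidation of arylboronic esters with an amine N-oxide: the oxide oxygen adds to boron, the aryl group shifts from boron to oxygen with loss of trimethylamine, and the borate esters are hydrolysed on work-up. No base and no peroxide are present, so C2, the enone and the new catechol are not endangered.

Step 15
Reactants: 30 {(1R,2R)-1-[3,4-bis(benzyloxy)-2-methoxyphenyl]-6,7-dihydroxy-8-methoxy-1,2-dihydronaphthalene-2,3-diyl}bis{[4-(benzyloxy)phenyl]methanone}
Product: 31 [(1R,2R)-1-(3,4-dihydroxy-2-methoxyphenyl)-6,7-dihydroxy-8-methoxy-1,2-dihydronaphthalene-2,3-diyl]bis[(4-hydroxyphenyl)methanone]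
Conditions: BCl3 (10 equiv), pentamethylbenzene (12 equiv), CH2Cl2, −78 °C; MeOH quench at −78 °C
Reagents that add atoms: none
Why: Lewis-acid cleavage of aryl benzyl ethers with a cation scavenger: BCl3 ionises the four O–benzyl bonds at −78 °C, pentamethylbenzene traps the benzyl cations before they alkylate the electron-rich rings, and aryl methyl ethers are left at this temperature. The cold aprotic medium gives C2 little chance to enolise; hydrogenolysis is avoided because it would saturate C3=C4.

## Compound list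

1 | 2,3,4-trihydroxybenzaldehyde | O=Cc1ccc(O)c(O)c1O | starting material
2 | 3,4-bis(benzyloxy)-2-hydroxybenzaldehyde | O=Cc1ccc(OCc2ccccc2)c(OCc2ccccc2)c1O | intermediate
3 | 3,4-bis(benzyloxy)-2-methoxybenzaldehyde | O=Cc1ccc(OCc2ccccc2)c(OCc2ccccc2)c1OC | intermediate
4 | (triphenylphosphoranylidene)acetaldehyde | O=CC=P(c1ccccc1)(c1ccccc1)c1ccccc1 | starting material
5 | (2E)-3-[3,4-bis(benzyloxy)-2-methoxyphenyl]prop-2-enal | O=C/C=C/c1ccc(OCc2ccccc2)c(OCc2ccccc2)c1OC | intermediate
6 | 1-[4-(benzyloxy)phenyl]ethanone | CC(=O)c1ccc(OCc2ccccc2)cc1 | starting material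
7 | {1-[4-(benzyloxy)phenyl]ethenyl}oxy(trimethyl)silane | C=C(O[Si](C)(C)C)c1ccc(OCc2ccccc2)cc1 | intermediate
8 | (3R)-3-[3,4-bis(benzyloxy)-2-methoxyphenyl]-5-[4-(benzyloxy)phenyl]-5-oxopentanal | O=CC[C@@H](c1ccc(OCc2ccccc2)c(OCc2ccccc2)c1OC)CC(=O)c1ccc(OCc2ccccc2)cc1 | intermediate
9 | (3R)-3-[3,4-bis(benzyloxy)-2-methoxyphenyl]-1-[4-(benzyloxy)phenyl]-5,5-dimethoxypentan-1-one | COC(OC)C[C@@H](c1ccc(OCc2ccccc2)c(OCc2ccccc2)c1OC)CC(=O)c1ccc(OCc2ccccc2)cc1 | intermediate (not isolated)
10 | {(3R)-3-[3,4-bis(benzyloxy)-2-methoxyphenyl]-1-[4-(benzyloxy)phenyl]-5-methoxypenta-1,4-dien-1-yl}oxy(trimethyl)silane (alkene isomers) | COC=C[C@@H](c1ccc(OCc2ccccc2)c(OCc2ccccc2)c1OC)C=C(O[Si](C)(C)C)c1ccc(OCc2ccccc2)cc1 | intermediate (not isolated)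
11 | (3S)-3-[3,4-bis(benzyloxy)-2-methoxyphenyl]-1-[4-(benzyloxy)phenyl]-5-methoxypent-4-en-1-one (E/Z mixture) | COC=C[C@@H](c1ccc(OCc2ccccc2)c(OCc2ccccc2)c1OC)CC(=O)c1ccc(OCc2ccccc2)cc1 | intermediate
12 | (3R)-3-[3,4-bis(benzyloxy)-2-methoxyphenyl]-1-[4-(benzyloxy)phenyl]-4,5-dibromo-5-methoxypentan-1-one (diastereomers at C4 and C5) | COC(Br)C(Br)[C@@H](c1ccc(OCc2ccccc2)c(OCc2ccccc2)c1OC)CC(=O)c1ccc(OCc2ccccc2)cc1 | intermediate (not isolated)
13 | (3R)-3-[3,4-bis(benzyloxy)-2-methoxyphenyl]-1-[4-(benzyloxy)phenyl]-4-bromo-5-methoxypent-4-en-1-one (E/Z mixture) | COC=C(Br)[C@@H](c1ccc(OCc2ccccc2)c(OCc2ccccc2)c1OC)CC(=O)c1ccc(OCc2ccccc2)cc1 | intermediate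
14 | lithium (1Z,3S)-3-[3,4-bis(benzyloxy)-2-methoxyphenyl]-1-[4-(benzyloxy)phenyl]-5-methoxypent-1-en-4-yn-1-olate | [Li+].COC#C[C@@H](c1ccc(OCc2ccccc2)c(OCc2ccccc2)c1OC)/C=C(\[O-])c1ccc(OCc2ccccc2)cc1 | intermediate (not isolated)
15 | (3S)-3-[3,4-bis(benzyloxy)-2-methoxyphenyl]-1-[4-(benzyloxy)phenyl]-5-methoxypent-4-yn-1-one | COC#C[C@@H](c1ccc(OCc2ccccc2)c(OCc2ccccc2)c1OC)CC(=O)c1ccc(OCc2ccccc2)cc1 | intermediate
16 | 1-[4-(benzyloxy)phenyl]-2-bromoethanone | O=C(CBr)c1ccc(OCc2ccccc2)cc1 | starting material
17 | sodium (1Z,3S)-3-[3,4-bis(benzyloxy)-2-methoxyphenyl]-1-[4-(benzyloxy)phenyl]-5-methoxypent-1-en-4-yn-1-olate | [Na+].COC#C[C@@H](c1ccc(OCc2ccccc2)c(OCc2ccccc2)c1OC)/C=C(\[O-])c1ccc(OCc2ccccc2)cc1 | intermediate (not isolated)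
18 | 2-{(1S)-1-[3,4-bis(benzyloxy)-2-methoxyphenyl]-3-methoxyprop-2-yn-1-yl}-1,4-bis[4-(benzyloxy)phenyl]butane-1,4-dione (both C2 epimers) | COC#C[C@@H](c1ccc(OCc2ccccc2)c(OCc2ccccc2)c1OC)C(CC(=O)c1ccc(OCc2ccccc2)cc1)C(=O)c1ccc(OCc2ccccc2)cc1 | intermediate
19 | 3-(trimethylsilyl)prop-2-ynal | C[Si](C)(C)C#CC=O | starting material
20 | lithium 3-{(1S)-1-[3,4-bis(benzyloxy)-2-methoxyphenyl]-3-methoxyprop-2-yn-1-yl}-1,4-bis[4-(benzyloxy)phenyl]-4-oxobut-1-en-1-olate (both C2 epimers) | [Li+].COC#C[C@@H](c1ccc(OCc2ccccc2)c(OCc2ccccc2)c1OC)C(C=C([O-])c1ccc(OCc2ccccc2)cc1)C(=O)c1ccc(OCc2ccccc2)cc1 | intermediate (not isolated)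
21 | lithium (6S)-4,5-bis[4-(benzyloxy)benzoyl]-6-[3,4-bis(benzyloxy)-2-methoxyphenyl]-8-methoxy-1-(trimethylsilyl)octa-1,7-diyn-3-olate (diastereomers at C3, C4, C5) | [Li+].COC#C[C@@H](c1ccc(OCc2ccccc2)c(OCc2ccccc2)c1OC)C(C(=O)c1ccc(OCc2ccccc2)cc1)C(C([O-])C#C[Si](C)(C)C)C(=O)c1ccc(OCc2ccccc2)cc1 | intermediate (not isolated)
22 | (6S)-4,5-bis[4-(benzyloxy)benzoyl]-6-[3,4-bis(benzyloxy)-2-methoxyphenyl]-8-methoxy-1-(trimethylsilyl)octa-1,7-diyn-3-yl acetate (diastereomers at C3, C4, C5) | COC#C[C@@H](c1ccc(OCc2ccccc2)c(OCc2ccccc2)c1OC)C(C(=O)c1ccc(OCc2ccccc2)cc1)C(C(OC(C)=O)C#C[Si](C)(C)C)C(=O)c1ccc(OCc2ccccc2)cc1 | intermediate (not isolated)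
23 | (2E)-3-{(1S)-1-[3,4-bis(benzyloxy)-2-methoxyphenyl]-3-methoxyprop-2-yn-1-yl}-1,4-bis[4-(benzyloxy)phenyl]-2-[3-(trimethylsilyl)prop-2-yn-1-ylidene]butane-1,4-dione (both C2 epimers) | COC#C[C@@H](c1ccc(OCc2ccccc2)c(OCc2ccccc2)c1OC)C(C(=O)c1ccc(OCc2ccccc2)cc1)/C(C(=O)c1ccc(OCc2ccccc2)cc1)=C\C#C[Si](C)(C)C | intermediate
24 | (2E)-3-{(1S)-1-[3,4-bis(benzyloxy)-2-methoxyphenyl]-3-methoxyprop-2-yn-1-yl}-1,4-bis[4-(benzyloxy)phenyl]-2-(prop-2-yn-1-ylidene)butane-1,4-dione (both C2 epimers) | COC#C[C@@H](c1ccc(OCc2ccccc2)c(OCc2ccccc2)c1OC)C(C(=O)c1ccc(OCc2ccccc2)cc1)/C(C(=O)c1ccc(OCc2ccccc2)cc1)=C\C#C | intermediate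
25 | lithium (3E)-3-[4-(benzyloxy)benzoyl]-1-[4-(benzyloxy)phenyl]-2-{(1S)-1-[3,4-bis(benzyloxy)-2-methoxyphenyl]-3-methoxyprop-2-yn-1-yl}hexa-1,3-dien-5-yn-1-olate | [Li+].COC#C[C@@H](c1ccc(OCc2ccccc2)c(OCc2ccccc2)c1OC)C(=C([O-])c1ccc(OCc2ccccc2)cc1)/C(C(=O)c1ccc(OCc2ccccc2)cc1)=C\C#C | intermediate (not isolated)
26 | (2E,3R)-3-{(1S)-1-[3,4-bis(benzyloxy)-2-methoxyphenyl]-3-methoxyprop-2-yn-1-yl}-1,4-bis[4-(benzyloxy)phenyl]-2-(prop-2-yn-1-ylidene)butane-1,4-dione | COC#C[C@@H](c1ccc(OCc2ccccc2)c(OCc2ccccc2)c1OC)[C@@H](C(=O)c1ccc(OCc2ccccc2)cc1)/C(C(=O)c1ccc(OCc2ccccc2)cc1)=C\C#C | intermediate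
27 | 2,2'-(ethyne-1,2-diyl)bis(4,4,5,5-tetramethyl-1,3,2-dioxaborolane) | CC1(C)OB(C#CB2OC(C)(C)C(C)(C)O2)OC1(C)C | starting material
28 | {(1R,2R)-1-[3,4-bis(benzyloxy)-2-methoxyphenyl]-8-methoxy-6,7-bis(4,4,5,5-tetramethyl-1,3,2-dioxaborolan-2-yl)-1,2-dihydronaphthalene-2,3-diyl}bis{[4-(benzyloxy)phenyl]methanone} | COc1c([C@@H]2c3c(cc(B4OC(C)(C)C(C)(C)O4)c(B4OC(C)(C)C(C)(C)O4)c3OC)C=C(C(=O)c3ccc(OCc4ccccc4)cc3)[C@@H]2C(=O)c2ccc(OCc3ccccc3)cc2)ccc(OCc2ccccc2)c1OCc1ccccc1 | intermediate
29 | {(1R,2R)-1-[3,4-bis(benzyloxy)-2-methoxyphenyl]-8-methoxy-6,7-bis[(4,4,5,5-tetramethyl-1,3,2-dioxaborolan-2-yl)oxy]-1,2-dihydronaphthalene-2,3-diyl}bis{[4-(benzyloxy)phenyl]methanone} | COc1c([C@@H]2c3c(cc(OB4OC(C)(C)C(C)(C)O4)c(OB4OC(C)(C)C(C)(C)O4)c3OC)C=C(C(=O)c3ccc(OCc4ccccc4)cc3)[C@@H]2C(=O)c2ccc(OCc3ccccc3)cc2)ccc(OCc2ccccc2)c1OCc1ccccc1 | intermediate (not isolated)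
30 | {(1R,2R)-1-[3,4-bis(benzyloxy)-2-methoxyphenyl]-6,7-dihydroxy-8-methoxy-1,2-dihydronaphthalene-2,3-diyl}bis{[4-(benzyloxy)phenyl]methanone} | COc1c([C@@H]2c3c(cc(O)c(O)c3OC)C=C(C(=O)c3ccc(OCc4ccccc4)cc3)[C@@H]2C(=O)c2ccc(OCc3ccccc3)cc2)ccc(OCc2ccccc2)c1OCc1ccccc1 | intermediate
31 | [(1R,2R)-1-(3,4-dihydroxy-2-methoxyphenyl)-6,7-dihydroxy-8-methoxy-1,2-dihydronaphthalene-2,3-diyl]bis[(4-hydroxyphenyl)methanone] | COc1c([C@@H]2c3c(cc(O)c(O)c3OC)C=C(C(=O)c3ccc(O)cc3)[C@@H]2C(=O)c2ccc(O)cc2)ccc(O)c1O | target

## Step count and least certain steps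

Total: 15 steps. Longest linear sequence: 14 steps (steps 1 to 3 and 5 to 15; step 4 is a one-step side branch).

**Step 13 (key step).** The most likely failure is that 26 oligomerises through its unhindered terminal alkyne faster than the cobaltacycle is captured by the hindered, electron-poor alkyne 27; long heating would then also erode C2. Changes of conditions come first (CpCo(C2H4)2 at low temperature, or Cp*RuCl(cod) in 1,2-dichloroethane at room temperature). The fallback changes the third alkyne. From 26, cocyclisation with bis(trimethylsilyl)ethyne as co-solvent under CpCo(CO)2 and light should give the 6,7-bis(trimethylsilyl) arene F1. Double ipso-iododesilylation with ICl would give the 6,7-diiodide F2, and Miyaura borylation (PdCl2(dppf), B2pin2, KOAc) returns to 28.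

**Step 7 (with step 8).** The bromo-oxocarbenium ion formed from 11 may be captured by the ketone oxygen (ring closure to a cyclic acetal), or bromine may attack the alkoxyarene, before the open dibromide forms. The fallback carries the ketone at the alcohol level. From 11, NaBH4 gives the alcohol F3 and t-BuMe2SiCl with imidazole the silyl ether F4. Bromine and DBU as in step 7 then give the bromo enol ether F5, and LiN(i-Pr)2 the methoxyalkyne F6. Bu4NF frees the alcohol F7, and a Parikh–Doering oxidation (SO3·pyridine, DMSO, i-Pr2NEt) returns to 15.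

**Step 9.** Proton transfer from the acidic bromoketone 16 to the enolate 17, followed by self-condensation of 16, may compete with C-alkylation. The fallback forms C2–C3 by an acyl-anion addition. From 15, deprotonation as in step 9 and dimethylmethyleneiminium iodide give the Mannich base F8. Quaternisation with MeI and elimination with NaHCO3 give the α-methylene ketone F9. A Stetter reaction with 4-(benzyloxy)benzaldehyde (3-benzyl-5-(2-hydroxyethyl)-4-methylthiazolium chloride, Et3N, dioxane, 70 °C) returns to 18.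

**Step 12.** Protonation of 25 may show poor facial selectivity, because the slim alkynyl group on C1 can take the in-plane position in place of hydrogen, or it may occur at C4. The fallback moves the same operation into the ring, where the C1 aryl group is held pseudo-axial. From 24, the cycloaddition of step 13 is run on the epimer mixture and gives 28 together with its C2 epimer F10. LiN(SiMe3)2 at −78 °C followed by aqueous NH4Cl should protonate the ring dienolate on the face away from the C1 aryl group and return to 28.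

**Step 15.** Lewis-acid-promoted enolisation at C2 during debenzylation would cost the cis arrangement. The fallback repairs it on a silylated form. From 30, the crude product of the BCl3 step is treated with Et3SiCl and imidazole. This gives the hexakis(triethylsilyl) ether F12 and, from epimerised material, its C2 epimer F11. LiN(SiMe3)2 at −78 °C and aqueous NH4Cl converge both on F12, and HF·pyridine returns to 31.

## Further compounds

F1 | step 13 | {(1R,2R)-1-[3,4-bis(benzyloxy)-2-methoxyphenyl]-8-methoxy-6,7-bis(trimethylsilyl)-1,2-dihydronaphthalene-2,3-diyl}bis{[4-(benzyloxy)phenyl]methanone} | COc1c([C@@H]2c3c(cc([Si](C)(C)C)c([Si](C)(C)C)c3OC)C=C(C(=O)c3ccc(OCc4ccccc4)cc3)[C@@H]2C(=O)c2ccc(OCc3ccccc3)cc2)ccc(OCc2ccccc2)c1OCc1ccccc1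
F2 | step 13 | {(1R,2R)-1-[3,4-bis(benzyloxy)-2-methoxyphenyl]-6,7-diiodo-8-methoxy-1,2-dihydronaphthalene-2,3-diyl}bis{[4-(benzyloxy)phenyl]methanone} | COc1c([C@@H]2c3c(cc(I)c(I)c3OC)C=C(C(=O)c3ccc(OCc4ccccc4)cc3)[C@@H]2C(=O)c2ccc(OCc3ccccc3)cc2)ccc(OCc2ccccc2)c1OCc1ccccc1
F3 | step 7 | (3S)-3-[3,4-bis(benzyloxy)-2-methoxyphenyl]-1-[4-(benzyloxy)phenyl]-5-methoxypent-4-en-1-ol (carbinol epimers, E/Z mixture) | COC=C[C@@H](c1ccc(OCc2ccccc2)c(OCc2ccccc2)c1OC)CC(O)c1ccc(OCc2ccccc2)cc1
F4 | step 7 | tert-butyldimethylsilyl ether of F3 | COC=C[C@@H](c1ccc(OCc2ccccc2)c(OCc2ccccc2)c1OC)CC(O[Si](C)(C)C(C)(C)C)c1ccc(OCc2ccccc2)cc1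
F5 | step 7 | (3R)-4-bromo analogue of F4 (2-bromovinyl ether, E/Z mixture) | COC=C(Br)[C@@H](c1ccc(OCc2ccccc2)c(OCc2ccccc2)c1OC)CC(O[Si](C)(C)C(C)(C)C)c1ccc(OCc2ccccc2)cc1
F6 | step 7 | tert-butyldimethylsilyl ether of (3S)-3-[3,4-bis(benzyloxy)-2-methoxyphenyl]-1-[4-(benzyloxy)phenyl]-5-methoxypent-4-yn-1-ol | COC#C[C@@H](c1ccc(OCc2ccccc2)c(OCc2ccccc2)c1OC)CC(O[Si](C)(C)C(C)(C)C)c1ccc(OCc2ccccc2)cc1
F7 | step 7 | (3S)-3-[3,4-bis(benzyloxy)-2-methoxyphenyl]-1-[4-(benzyloxy)phenyl]-5-methoxypent-4-yn-1-ol (carbinol epimers) | COC#C[C@@H](c1ccc(OCc2ccccc2)c(OCc2ccccc2)c1OC)CC(O)c1ccc(OCc2ccccc2)cc1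
F8 | step 9 | (3S)-3-[3,4-bis(benzyloxy)-2-methoxyphenyl]-1-[4-(benzyloxy)phenyl]-2-[(dimethylamino)methyl]-5-methoxypent-4-yn-1-one (both C2 epimers) | COC#C[C@@H](c1ccc(OCc2ccccc2)c(OCc2ccccc2)c1OC)C(CN(C)C)C(=O)c1ccc(OCc2ccccc2)cc1
F9 | step 9 | (3S)-3-[3,4-bis(benzyloxy)-2-methoxyphenyl]-1-[4-(benzyloxy)phenyl]-5-methoxy-2-methylidenepent-4-yn-1-one | COC#C[C@@H](c1ccc(OCc2ccccc2)c(OCc2ccccc2)c1OC)C(=C)C(=O)c1ccc(OCc2ccccc2)cc1
F10 | step 12 | (1R,2S) epimer of 28 | COc1c([C@@H]2c3c(cc(B4OC(C)(C)C(C)(C)O4)c(B4OC(C)(C)C(C)(C)O4)c3OC)C=C(C(=O)c3ccc(OCc4ccccc4)cc3)[C@H]2C(=O)c2ccc(OCc3ccccc3)cc2)ccc(OCc2ccccc2)c1OCc1ccccc1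
F11 | step 15 | hexakis(triethylsilyl) ether of the (1R,2S) epimer of 31 | COc1c([C@@H]2c3c(cc(O[Si](CC)(CC)CC)c(O[Si](CC)(CC)CC)c3OC)C=C(C(=O)c3ccc(O[Si](CC)(CC)CC)cc3)[C@H]2C(=O)c2ccc(O[Si](CC)(CC)CC)cc2)ccc(O[Si](CC)(CC)CC)c1O[Si](CC)(CC)CC
F12 | step 15 | hexakis(triethylsilyl) ether of 31, (1R,2R) | COc1c([C@@H]2c3c(cc(O[Si](CC)(CC)CC)c(O[Si](CC)(CC)CC)c3OC)C=C(C(=O)c3ccc(O[Si](CC)(CC)CC)cc3)[C@@H]2C(=O)c2ccc(O[Si](CC)(CC)CC)cc2)ccc(O[Si](CC)(CC)CC)c1O[Si](CC)(CC)CC
A1 | alternative 1 | 8-methoxy-9-[2-methoxy-3,4-bis(methoxymethoxy)phenyl]-6,7-bis(methoxymethoxy)-1,3-bis[4-(methoxymethoxy)phenyl]-4,9-dihydronaphtho[2,3-c]furan-4-ol | COc1c([C@@H]2c3c(cc(OCOC)c(OCOC)c3OC)[C@@H](O)c3c(-c4ccc(OCOC)cc4)oc(-c4ccc(OCOC)cc4)c32)ccc(OCOC)c1OCOC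
A2 | alternative 1 | 4-{bis[2-methoxy-3,4-bis(methoxymethoxy)phenyl]methyl}-2,5-bis[4-(methoxymethoxy)phenyl]furan-3-carbaldehyde | COc1c(C(c2ccc(OCOC)c(OCOC)c2OC)c2c(C=O)c(-c3ccc(OCOC)cc3)oc2-c2ccc(OCOC)cc2)ccc(OCOC)c1OCOC
A3 | alternative 2 | hexakis(tert-butyldimethylsilyl) ether of 31 | COc1c([C@@H]2c3c(cc(O[Si](C)(C)C(C)(C)C)c(O[Si](C)(C)C(C)(C)C)c3OC)C=C(C(=O)c3ccc(O[Si](C)(C)C(C)(C)C)cc3)[C@@H]2C(=O)c2ccc(O[Si](C)(C)C(C)(C)C)cc2)ccc(O[Si](C)(C)C(C)(C)C)c1O[Si](C)(C)C(C)(C)C
A4 | alternative 2 | 2-methoxy-3,4-bis(tert-butyldimethylsilyloxy)-6-{1-[2-methoxy-3,4-bis(tert-butyldimethylsilyloxy)phenyl]-2-[4-(tert-butyldimethylsilyloxy)benzoyl]-4-[4-(tert-butyldimethylsilyloxy)phenyl]but-3-yn-1-yl}benzaldehyde, C1 and C2 configured as in 31 | COc1c([C@H](c2c(C=O)cc(O[Si](C)(C)C(C)(C)C)c(O[Si](C)(C)C(C)(C)C)c2OC)[C@H](C#Cc2ccc(O[Si](C)(C)C(C)(C)C)cc2)C(=O)c2ccc(O[Si](C)(C)C(C)(C)C)cc2)ccc(O[Si](C)(C)C(C)(C)C)c1O[Si](C)(C)C(C)(C)C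
A5 | alternative 3 | {(1R,2R)-1-(3,4-dihydroxy-2-methoxyphenyl)-8-methoxy-6,7-bis(methoxymethoxy)-1,2-dihydronaphthalene-2,3-diyl}bis{[4-(methoxymethoxy)phenyl]methanone} | COc1c([C@@H]2c3c(cc(OCOC)c(OCOC)c3OC)C=C(C(=O)c3ccc(OCOC)cc3)[C@@H]2C(=O)c2ccc(OCOC)cc2)ccc(O)c1O
A6 | alternative 3 | 2-{2-[(3,4-dihydroxy-2-methoxyphenyl)(hydroxy)methyl]-3-methoxy-4,5-bis(methoxymethoxy)benzylidene}-1,4-bis[4-(methoxymethoxy)phenyl]butane-1,4-dione (ring A aryl cis to the CH2 group, carbinol configuration open) | COc1c(C(O)c2c(/C=C(\CC(=O)c3ccc(OCOC)cc3)C(=O)c3ccc(OCOC)cc3)cc(OCOC)c(OCOC)c2OC)ccc(O)c1O
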